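# Proposed synthesis of CNP0180483.4 by enone–ynol ether photocycloaddition and electrocyclic ring expansion

Atoms carry germacrane numbers (C1–C15). Compounds are numbered 1–40 in the order of the steps. DMB = 3,4-dimethoxybenzyl, PMB = 4-methoxybenzyl, TBS = tert-butyldimethylsilyl.

## Analysis of the target

The target is a germacrane lactone of the furanoheliangolide type. Its ten-membered carbocycle (C1–C10) is bridged by an oxygen between C3 and C10, which with the C1 ketone and the C2=C3 bond makes a furan-3(2H)-one. The carbocycle is trans-fused at C6/C7 to an α-methylene γ-lactone (C12 carbonyl, C11=C13). C8 bears a methacrylate, C4 a hydroxymethyl group (C15), and C10 is a fully substituted ether carbon with the C14 methyl group.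

The four stereocentres are (6R,7R,8R,10S). H6 and H7 are trans. O8, O10 and the C7–C11 bond lie on one face of the carbocycle and O6 on the other, so O8 and O10 are 1,3-syn across C9.

The dienone C1(=O)–C2=C3–C4=C5 has C1 and C4 on opposite sides of C2=C3, as the five-membered ring dictates (the descriptor is 2Z only because the ring oxygen outranks C4). It is cis at C4=C5 (4Z).

Sensitive points are the two acrylate-type acceptors, the free allylic alcohol, the acidity of C6–H at the end of the dienone, and the readiness of the lactone to move from O6 to a free O8 under base.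

The difficulty is to close a strained ten-membered ring that holds a trisubstituted Z alkene beside the furanone without disturbing the quaternary C10–O bond and three contiguous stereocentres.

The route rests on one observation: "C1 outward on C2, C6 inward on C5" in the diene C2=C3–C4=C5 is what conrotatory opening of a cyclobutene C2–C3=C4–C5 gives when it is cis-fused through C2–C5 to an eight-membered ring. The oxygen on C10 is placed to deliver C3 to C2.

## Retrosynthetic reasoning

**40 back to 36 (C8–O acyl bond and two O-protecting groups).** The methacrylate comes from 37 and 38 in the last-but-one step, because it would survive neither enolate, organolithium nor photochemical conditions. The C15 silyl ether of 39 goes last so that the primary allylic alcohol never competes in the acylation. O8 is freed from its benzyl-type ether (36 to 37) only after all strongly basic steps, since a free O8 next to the lactone invites translactonisation.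

**36 back to 33 (C11=C13).** The exocyclic methylene is removed. A 1,1-disubstituted acrylate two atoms away from C5 would offer the excited enone a second partner that the rule of five also favours. The forward step is a Mannich reaction and elimination on the lactone enolate, which must take C11–H in preference to C6–H.

**33 back to 31 (oxidation level of C12).** The lactone carbonyl is traced to a methyl acetal. The alkynyl ether can only be made with an alkyllithium, which a lactone would not survive. A C8 ketone, which precedes the C8 carbinol, would also carry a β-acyloxy leaving group if the lactone were in place. The acetal removes both problems and is turned back into the lactone once the sensitive alkyne is gone.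

**31 back to 29 (key disconnection).** C2–C3 and C4–C5 are cut and C2–C5 is rejoined. This turns the ten-membered dienone into a cis-cyclooctenone whose C10 oxygen carries the C3≡C4–C15 unit as an alkynyl ether. Both bonds flank the diene whose geometry is the problem, the tether already exists in the target as the furanone oxygen, and an eight-membered ring is far easier to close than a ten-membered one. The forward step must add the alkyne across C2=C5 with C3 on C2 and open the cyclobutene 30 in the one sense that the five-membered ring allows.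

**29 back to 23 and 24 (C4–C15, the triple bond, the C1 ketone).** C15 comes from 24, the alkyne from a 1,2-dichlorovinyl ether, the ketone from the allylic alcohol. The order is forced. The alkynyl ether must follow the metathesis, because ruthenium carbenes consume electron-rich alkynes. It must precede the ketone, because it is made with an alkyllithium.

**23 back to 22 (C2=C5).** Ring-closing metathesis; a cis alkene is the only outcome in an eight-membered ring.

**22 back to 16 and 17 (C1–C2 and O10–C3).** The vinyl carbinol comes from aldehyde 21. The dichlorovinyl ether is put on with 17 at the stage of 16, where the tertiary hydroxyl is the only free one. O1 and O8 carry benzyl-type ethers of different oxidation potential: they cannot migrate to the neighbouring alkoxide as silyl groups could, and the one on O1 can be removed first.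

**16 back to 14 (C8–H).** The C8 carbinol comes from a ketone by a reduction directed by the free tertiary hydroxyl on C10, which fixes the 1,3-syn relation. This is why the reduction precedes the etherification of O10.

**14 back to 9 (functional group changes).** The ketone comes from a dithiane, the C6 vinyl group from the silyloxymethyl group through an aldehyde, and the acetal from the lactone.

**9 back to 5 and 7 (C7–C8).** Conjugate addition of the C8 acyl-anion equivalent to the butenolide joins the two chiral-pool pieces and sets C7 trans to C6.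

**5 back to 2 and 3; 2 back to 1; 7 back to 6 (C8–C9).** The dithiane anion opens the epoxide at its CH2 terminus, so the quaternary centre C10 is bought with 1 and never made or broken.

## Alternatives that were turned down

**Alternative 1:** The carbocycle of A1 is cut at C1–C10 and is thought of as arising from a six-membered ring holding C3 to C8, whose C3–C8 bond is given up. Forward, two tertiary alkoxides on C3 and C8, each flanked by an enol ether, would undergo a dianionic oxy-Cope shift that forms C1–C10 and opens the cyclohexene to the ten-membered 3,8-dione A1.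
- For it: anion-accelerated oxy-Cope ring expansions are well documented. The cis C4=C5 bond is inherited from the six-membered ring, so its geometry is not at risk; on this point it is stronger than the chosen route. The hindered C1–C10 bond, including the quaternary centre, is made in a pericyclic step.
- Against it: both termini are tri- and tetrasubstituted enol ethers whose geometry must be controlled to set C1 and C10, and C1 is a stereocentre that is later destroyed. A1 holds neither furanone nor lactone, so a long sequence follows: oxidation at C1, cyclodehydration with O10, reduction of the C8 ketone on a flexible ring, oxidation of C12 and lactonisation. In A1 the C10 ether is β and C7 is α to the C8 ketone, so elimination and epimerisation threaten under the basic conditions.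
- Comparison: the chosen route gives furanone and Z alkene together with the ring, and sets C7, C8 and C10 on an open chain. Its price is a key step without direct precedent.

**Alternative 2:** The bonds O–C10 and C9–C10 of A2 are disconnected together. Forward, a copper carbenoid at C10 would be trapped by the ring oxygen of a six-membered cyclic allylic ether (oxygen bound to C3 and C7). The oxonium ylide would then rearrange [2,3]: O–C7 breaks, C9–C10 forms, and the oxolanone and the ten-membered ring of A2 appear at once.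
- For it: ring-expanding ylide shifts to oxygen-bridged medium rings are established. The step builds the quaternary C10–O centre and both rings in one operation without light. On precedent it is stronger than the chosen route.
- Against it: the carbenoid carbon carries a methyl group, so 1,2-hydride shift and [1,2] shift of the ylide compete. The configuration of C10 depends on the face of the ylide. A2 needs dehydrogenation across C2–C3 to reach the furanone. C7 and C8 arrive as a silyl enol ether, so both stereocentres would have to be set late on the ten-membered ring.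
- Comparison: the chosen route has all four stereocentres fixed before ring construction and delivers the furanone at its final oxidation level.

**Alternative 3:** Only the lactone C–O bond at C6 is disconnected, with the alkene moved to C5=C6 and an epoxide spanning C4 and C15. Forward, a zerovalent palladium catalyst would ionise the C4–O bond, and the C12 carboxylate would attack C6 of the allyl unit C4–C5–C6 to give A3.
- For it: the reaction type is mild, catalytic and well precedented. It delivers the C15 alcohol unprotected and the lactone without an oxidation, which is more economical at the end than the sequence chosen here.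
- Against it: it is a late functional-group exchange and leaves the furanone-bridged ten-membered ring unmade. Attack at C4 instead of C6, equilibration of the allyl complex (which decides Z against E), and the stereochemical course at C6 must all go the right way on a strained ring.
- Comparison: the chosen route builds the ring system itself.

Key step: step 19

## Route

Assumption: the acetal carbon C12 (compounds 10–13, 30–32 and all in between) and the carbinol carbon C1 (22–28) form as both epimers and are drawn without configuration, because each becomes trigonal again (steps 18 and 20).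

Step 1
Reactants: 1 (R)-(2-methyloxiran-2-yl)methanol [(R)-2-methylglycidol]
Product: 2 (S)-2-{[(3,4-dimethoxybenzyl)oxy]methyl}-2-methyloxirane
Conditions: NaH, 3,4-(MeO)2C6H3CH2Cl, Bu4NI (cat.), THF/DMF, 0 °C to rt
Reagents that add atoms: 3,4-dimethoxybenzyl chloride, COc1ccc(CCl)cc1OC
Why: Williamson etherification; the stereocentre is not involved (the Payne rearrangement of this alkoxide is degenerate), and the descriptor changes from R to S only through the priority rules.

Step 2
Reactants: 2 (S)-2-{[(3,4-dimethoxybenzyl)oxy]methyl}-2-methyloxirane; 3 1,3-dithiane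
Product: 5 (S)-1-[(3,4-dimethoxybenzyl)oxy]-3-(1,3-dithian-2-yl)-2-methylpropan-2-ol, via 2-lithio-1,3-dithiane 4 (not isolated)
Conditions: 3, n-BuLi, THF, −30 °C; then 2, −30 °C to rt; aq NH4Cl
Reagents that add atoms: none
Why: Corey–Seebach alkylation: the dithiane anion opens the 2,2-disubstituted epoxide at its CH2 terminus (SN2), which leaves the quaternary centre C10 untouched and frees its oxygen as the tertiary alcohol.

Step 3
Reactants: 6 (S)-5-(hydroxymethyl)furan-2(5H)-one
Product: 7 (S)-5-{[(tert-butyldimethylsilyl)oxy]methyl}furan-2(5H)-one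
Conditions: t-BuMe2SiCl, imidazole, CH2Cl2, 0 °C to rt
Reagents that add atoms: tert-butyldimethylsilyl chloride, CC(C)(C)[Si](C)(C)Cl
Why: Standard silylation of the primary alcohol; the bulky group later shields one face of the butenolide.

Step 4
Reactants: 5 (S)-1-[(3,4-dimethoxybenzyl)oxy]-3-(1,3-dithian-2-yl)-2-methylpropan-2-ol; 7 (S)-5-{[(tert-butyldimethylsilyl)oxy]methyl}furan-2(5H)-one
Product: 9 (4S,5S)-5-{[(tert-butyldimethylsilyl)oxy]methyl}-4-{2-[(S)-3-[(3,4-dimethoxybenzyl)oxy]-2-hydroxy-2-methylpropyl]-1,3-dithian-2-yl}dihydrofuran-2(3H)-one, via dilithio derivative 8 (not isolated)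
Conditions: 5, n-BuLi (2.2 equiv), THF, −30 to −10 °C; HMPA, −78 °C; then 7; aq NH4Cl
Reagents that add atoms: none
Why: Conjugate (1,4) addition of a 2-lithio-1,3-dithiane, the acyl-anion equivalent of C8, to the butenolide, directed to the β-carbon by HMPA; the nucleophile enters anti to the silyloxymethyl group on C6, so C7 is set trans to C6 by substrate control.

Step 5
Reactants: 9 (4S,5S)-5-{[(tert-butyldimethylsilyl)oxy]methyl}-4-{2-[(S)-3-[(3,4-dimethoxybenzyl)oxy]-2-hydroxy-2-methylpropyl]-1,3-dithian-2-yl}dihydrofuran-2(3H)-one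
Product: 11 [(2S,3S)-3-{2-[(S)-3-[(3,4-dimethoxybenzyl)oxy]-2-hydroxy-2-methylpropyl]-1,3-dithian-2-yl}-5-methoxytetrahydrofuran-2-yl]methanol (both C12 epimers), via lactol 10 (not isolated)
Conditions: iBu2AlH, CH2Cl2, −78 °C; then MeOH, camphorsulfonic acid (cat.), rt
Reagents that add atoms: methanol, CO
Why: Partial reduction of the lactone and Fischer acetalisation of the lactol in methanol; the same acid removes the primary silyl ether. Masking C12 takes the carbonyl out of reach of the organolithium of step 16 and prevents β-acyloxy elimination once C8 is a ketone.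

Step 6
Reactants: 11 [(2S,3S)-3-{2-[(S)-3-[(3,4-dimethoxybenzyl)oxy]-2-hydroxy-2-methylpropyl]-1,3-dithian-2-yl}-5-methoxytetrahydrofuran-2-yl]methanol
Product: 12 (2S,3S)-3-{2-[(S)-3-[(3,4-dimethoxybenzyl)oxy]-2-hydroxy-2-methylpropyl]-1,3-dithian-2-yl}-5-methoxytetrahydrofuran-2-carbaldehyde
Conditions: SO3·pyridine, DMSO, iPr2NEt, CH2Cl2, 0 °C
Reagents that add atoms: none
Why: Parikh–Doering oxidation of the primary alcohol; activated-DMSO conditions do not oxidise the dithiane sulfur, and the tertiary alcohol is inert.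

Step 7
Reactants: 12 (2S,3S)-3-{2-[(S)-3-[(3,4-dimethoxybenzyl)oxy]-2-hydroxy-2-methylpropyl]-1,3-dithian-2-yl}-5-methoxytetrahydrofuran-2-carbaldehyde
Product: 13 (S)-1-[(3,4-dimethoxybenzyl)oxy]-3-{2-[(2R,3S)-5-methoxy-2-vinyltetrahydrofuran-3-yl]-1,3-dithian-2-yl}-2-methylpropan-2-ol
Conditions: Ph3PCH3Br, KN(SiMe3)2, THF, −78 to 0 °C
Reagents that add atoms: methyltriphenylphosphonium bromide, C[P+](c1ccccc1)(c1ccccc1)c1ccccc1.[Br-]
Why: Wittig methylenation of the aldehyde, run while C8 is still a dithiane so that no second carbonyl competes; excess ylide compensates for the free tertiary hydroxyl.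

Step 8
Reactants: 13 (S)-1-[(3,4-dimethoxybenzyl)oxy]-3-{2-[(2R,3S)-5-methoxy-2-vinyltetrahydrofuran-3-yl]-1,3-dithian-2-yl}-2-methylpropan-2-ol
Product: 14 (S)-4-[(3,4-dimethoxybenzyl)oxy]-3-hydroxy-1-[(2R,3S)-5-methoxy-2-vinyltetrahydrofuran-3-yl]-3-methylbutan-1-one
Conditions: MeI, CaCO3, MeCN/H2O (9:1), 45 °C
Reagents that add atoms: water, O
Why: Alkylative hydrolysis of the dithiane (Corey–Seebach unmasking) under buffered neutral conditions; the β-alkoxy ketone is not exposed to base, so neither loss of O6 nor epimerisation at C7 is expected.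

Step 9
Reactants: 14 (S)-4-[(3,4-dimethoxybenzyl)oxy]-3-hydroxy-1-[(2R,3S)-5-methoxy-2-vinyltetrahydrofuran-3-yl]-3-methylbutan-1-one
Product: 15 (2S,4R)-1-[(3,4-dimethoxybenzyl)oxy]-4-[(2R,3R)-5-methoxy-2-vinyltetrahydrofuran-3-yl]-2-methylbutane-2,4-diol
Conditions: Et2BOMe, THF/MeOH (4:1), −78 °C; NaBH4; then MeOH, evaporation
Reagents that add atoms: none
Why: Narasaka–Prasad reduction: the tertiary hydroxyl and the ketone form a six-membered boron chelate, external hydride adds axially and gives the 1,3-syn diol. C8 (R) is set relative to C10, with the larger CH2O-benzyl arm equatorial and the methyl group axial in the chelate.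

Step 10
Reactants: 15 (2S,4R)-1-[(3,4-dimethoxybenzyl)oxy]-4-[(2R,3R)-5-methoxy-2-vinyltetrahydrofuran-3-yl]-2-methylbutane-2,4-diol
Product: 16 (2S,4R)-1-[(3,4-dimethoxybenzyl)oxy]-4-[(4-methoxybenzyl)oxy]-4-[(2R,3R)-5-methoxy-2-vinyltetrahydrofuran-3-yl]-2-methylbutan-2-ol
Conditions: NaH (1.1 equiv), 4-MeOC6H4CH2Cl, Bu4NI (cat.), DMF, 0 °C
Reagents that add atoms: 4-methoxybenzyl chloride, COc1ccc(CCl)cc1
Why: Williamson etherification at the secondary alkoxide; the tertiary hydroxyl is too hindered to be alkylated. A benzyl-type ether is used on O8 because a silyl group could migrate to the tertiary alkoxide in step 11.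

Step 11
Reactants: 16 (2S,4R)-1-[(3,4-dimethoxybenzyl)oxy]-4-[(4-methoxybenzyl)oxy]-4-[(2R,3R)-5-methoxy-2-vinyltetrahydrofuran-3-yl]-2-methylbutan-2-ol; 17 trichloroethylene
Product: 19 4-{[(2S,4R)-2-{[(E)-1,2-dichlorovinyl]oxy}-4-[(4-methoxybenzyl)oxy]-4-[(2R,3R)-5-methoxy-2-vinyltetrahydrofuran-3-yl]-2-methylbutoxy]methyl}-1,2-dimethoxybenzene, via dichloroacetylene 18 (not isolated)
Conditions: KH, THF, 0 °C; then 17, 0 °C to rt
Reagents that add atoms: none
Why: First stage of the Greene ynol ether synthesis: base converts 17 into 18, the tertiary alkoxide adds anti and is protonated to the (E)-1,2-dichlorovinyl ether. The tertiary hydroxyl is the only one in 16, and no carbonyl is present.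

Step 12
Reactants: 19 the (E)-1,2-dichlorovinyl ether of step 11
Product: 20 (2S,4R)-2-{[(E)-1,2-dichlorovinyl]oxy}-4-[(4-methoxybenzyl)oxy]-4-[(2R,3R)-5-methoxy-2-vinyltetrahydrofuran-3-yl]-2-methylbutan-1-ol
Conditions: DDQ (1.1 equiv), CH2Cl2/pH 7 buffer (10:1), 0 °C
Reagents that add atoms: none
Why: Oxidative debenzylation with DDQ; the 3,4-dimethoxybenzyl ether is the more electron-rich and is cleaved before the 4-methoxybenzyl ether (known order of reactivity). The electron-poor dichlorovinyl ether is inert.

Step 13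
Reactants: 20 (2S,4R)-2-{[(E)-1,2-dichlorovinyl]oxy}-4-[(4-methoxybenzyl)oxy]-4-[(2R,3R)-5-methoxy-2-vinyltetrahydrofuran-3-yl]-2-methylbutan-1-ol
Product: 21 (2S,4R)-2-{[(E)-1,2-dichlorovinyl]oxy}-4-[(4-methoxybenzyl)oxy]-4-[(2R,3R)-5-methoxy-2-vinyltetrahydrofuran-3-yl]-2-methylbutanal
Conditions: Dess–Martin periodinane, NaHCO3, CH2Cl2, 0 °C to rt
Reagents that add atoms: none
Why: Dess–Martin oxidation of the neopentyl-type primary alcohol; the aldehyde has no α-hydrogen, so C10 cannot epimerise.

Step 14
Reactants: 21 (2S,4R)-2-{[(E)-1,2-dichlorovinyl]oxy}-4-[(4-methoxybenzyl)oxy]-4-[(2R,3R)-5-methoxy-2-vinyltetrahydrofuran-3-yl]-2-methylbutanal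
Product: 22 (4S,6R)-4-{[(E)-1,2-dichlorovinyl]oxy}-6-[(4-methoxybenzyl)oxy]-6-[(2R,3R)-5-methoxy-2-vinyltetrahydrofuran-3-yl]-4-methylhex-1-en-3-ol (both epimers at the new carbinol C1)
Conditions: CH2=CHMgBr, THF, −78 to −20 °C; aq NH4Cl
Reagents that add atoms: vinylmagnesium bromide, C=C[Mg]Br
Why: Grignard addition to the aldehyde at low temperature; the new carbinol centre C1 forms as both epimers, which is of no consequence because it becomes the ketone in step 18.

Step 15
Reactants: 22 (4S,6R)-4-{[(E)-1,2-dichlorovinyl]oxy}-6-[(4-methoxybenzyl)oxy]-6-[(2R,3R)-5-methoxy-2-vinyltetrahydrofuran-3-yl]-4-methylhex-1-en-3-ol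
Product: 23 (3aR,4R,6S,9aR,Z)-6-{[(E)-1,2-dichlorovinyl]oxy}-2-methoxy-4-[(4-methoxybenzyl)oxy]-6-methyl-2,3,3a,4,5,6,7,9a-octahydrocycloocta[b]furan-7-ol
Conditions: second-generation Grubbs catalyst (H2IMes)(PCy3)Cl2Ru=CHPh (10 mol%), CH2Cl2 (2 mM), 40 °C
Reagents that add atoms: none
Why: Ring-closing metathesis of the two monosubstituted alkenes; the trans-fused acetal ring holds both chains close and the free allylic hydroxyl aids initiation. The dichlorovinyl ether is too hindered and electron-poor to engage the carbene, and an eight-membered ring can hold only the Z alkene.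

Step 16
Reactants: 23 the cyclooctenol of step 15; 24 formaldehyde
Product: 27 (3aR,4R,6S,9aR,Z)-6-[(3-hydroxyprop-1-yn-1-yl)oxy]-2-methoxy-4-[(4-methoxybenzyl)oxy]-6-methyl-2,3,3a,4,5,6,7,9a-octahydrocycloocta[b]furan-7-ol, via chloroalkynyl ether 25 (not isolated), via lithium alkynyl ether 26 (not isolated)
Conditions: n-BuLi (3.5 equiv), THF, −78 to −40 °C; then 24 (gas from cracked paraformaldehyde), −78 to −20 °C; pH 7 buffer
Reagents that add atoms: none
Why: Second stage of the Greene ynol ether synthesis: after the hydroxyl is deprotonated, n-BuLi eliminates HCl to 25 and exchanges the remaining chlorine for lithium to give 26, which adds to 24. Nothing in 23 (acetal, benzyl ether, alkene, alkoxide) is electrophilic, which is why lactone and ketone are absent at this stage.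

Step 17
Reactants: 27 the propargylic diol of step 16
Product: 28 (3aR,4R,6S,9aR,Z)-6-({3-[(tert-butyldimethylsilyl)oxy]prop-1-yn-1-yl}oxy)-2-methoxy-4-[(4-methoxybenzyl)oxy]-6-methyl-2,3,3a,4,5,6,7,9a-octahydrocycloocta[b]furan-7-ol
Conditions: t-BuMe2SiCl (1.05 equiv), imidazole, CH2Cl2, 0 °C
Reagents that add atoms: tert-butyldimethylsilyl chloride, CC(C)(C)[Si](C)(C)Cl
Why: Silylation of the primary propargylic hydroxyl in preference to the hindered secondary allylic one next to the quaternary carbon; the medium stays basic, so the ynol ether is not protonated.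

Step 18
Reactants: 28 the silyl ether of step 17
Product: 29 (3aR,4R,6S,9aR,Z)-6-({3-[(tert-butyldimethylsilyl)oxy]prop-1-yn-1-yl}oxy)-2-methoxy-4-[(4-methoxybenzyl)oxy]-6-methyl-3,3a,4,5,6,9a-hexahydrocycloocta[b]furan-7(2H)-one (the photochemical precursor; lactone carbonyl masked as methyl acetal)
Conditions: MnO2 (activated, excess), CH2Cl2, 0 °C to rt
Reagents that add atoms: none
Why: MnO2 oxidation of the allylic alcohol to the Z-enone under neutral heterogeneous conditions that leave the acid-sensitive ynol ether alone; both C1 epimers converge.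

Step 19
Reactants: 29 the cyclooctenone ynol ether of step 18
Product: 31 (4Z,6R,7R,8R,10S)-15-[(tert-butyldimethylsilyl)oxy]-3,10:6,12-diepoxy-12-methoxy-8-[(4-methoxybenzyl)oxy]-13-norgermacra-2,4-dien-1-one, via cyclobutene photoadduct 30 (not isolated)
Conditions: hν (366 nm, Pyrex), degassed MeCN (3 mM), NaHCO3 (solid), −20 °C; then 20 °C, dark
Reagents that add atoms: none
Why: Proposed new method: excitation of the enone (n→π*) and intersystem crossing give the triplet, whose α-carbon C2 bonds to the alkyne carbon C3 in a 5-exo-dig closure, the mode that the three-atom link C1–C10–O leaves open (rule of five); this closes the oxolanone ring. The resulting 1,4-diradical (vinyl at C4, alkyl at C5) closes C4–C5 after spin inversion to 30, a cyclobutene whose C3=C4 bond sits at the fusion with the five-membered ring and whose C2–C5 bond is shared with the eight-membered ring. 30 then opens thermally in a conrotatory 4π-electrocyclic reaction that breaks C2–C5, so the ten-membered ring arises by two-carbon ring expansion and not by cyclisation of a chain. The closest known reaction types are intramolecular enone–alkyne [2+2] photocycloadditions giving ring-fusion cyclobutenes and the thermal opening of cis-bicyclo[6.2.0]dec-9-enes to cis,trans-cyclodeca-1,3-dienes; an ynol ether as the alkyne partner and the direct formation of a furan-3(2H)-one have not been shown. No lasting stereocentre is formed: C2 and C5 are stereogenic only in 30, and C6, C7, C8 and C10 are spectators. The step needs regioselectivity (C2 to C3, C5 to C4), which the tether secures, and the 4Z geometry, which requires a cis fusion of the four- and eight-membered rings: the five-membered ring forces C1 outward on C2, and conrotation then turns C6 inward on C5. The cis fusion is expected because the diradical should close before the ring can twist into the arrangement needed for a trans fusion, which the C10–O–C3 bridge and the trans-fused acetal ring both resist. Strain at the ring-fusion alkene together with the donor oxygen on C3 and the acceptor carbonyl on C2 should bring the opening to room temperature or below, and light of 366 nm is used so that the more strongly absorbing product is spared.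

Step 20
Reactants: 31 the furanone dienone acetal of step 19
Product: 33 (4Z,6R,7R,8R,10S)-15-[(tert-butyldimethylsilyl)oxy]-3,10-epoxy-8-[(4-methoxybenzyl)oxy]-1-oxo-13-norgermacra-2,4-dien-12,6-olide, via lactol 32 (not isolated)
Conditions: pyridinium p-toluenesulfonate, acetone/H2O (10:1), rt; crude lactol, then TEMPO (cat.), PhI(OAc)2, CH2Cl2, rt
Reagents that add atoms: water, O
Why: Acid hydrolysis of the 2-methoxytetrahydrofuran acetal (much faster than loss of the primary silyl ether or attack on the vinylogous ester) and TEMPO-catalysed oxidation of the lactol restore the γ-lactone; both C12 epimers converge.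

Step 21
Reactants: 33 the 13-nor lactone of step 20
Product: 36 (4Z,6R,7R,8R,10S)-15-[(tert-butyldimethylsilyl)oxy]-3,10-epoxy-8-[(4-methoxybenzyl)oxy]-1-oxogermacra-2,4,11(13)-trien-12,6-olide, via Mannich base 34 (not isolated), via ammonium iodide 35 (not isolated)
Conditions: LiN(SiMe3)2, THF, −78 °C; Me2N=CH2 I, −78 to 0 °C; work-up; MeI, CH2Cl2, rt; then aq NaHCO3
Reagents that add atoms: N,N-dimethylmethyleneiminium iodide (Eschenmoser's salt), C=[N+](C)C.[I-]
Why: α-Methylenation through the lactone enolate (Mannich reaction with the Eschenmoser iminium salt, quaternisation, Hofmann-type elimination). Kinetic deprotonation at −78 °C is expected at C11 and not at the more hindered vinylogous position C6; no stereocentre is affected.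

Step 22
Reactants: 36 the α-methylene lactone of step 21
Product: 37 (4Z,6R,7R,8R,10S)-15-[(tert-butyldimethylsilyl)oxy]-3,10-epoxy-8-hydroxy-1-oxogermacra-2,4,11(13)-trien-12,6-olide
Conditions: DDQ, CH2Cl2/pH 7 buffer (10:1), 0 °C to rt
Reagents that add atoms: none
Why: Oxidative cleavage of the 4-methoxybenzyl ether with DDQ; the neutral conditions avoid migration of the lactone to the freed O8.

Step 23
Reactants: 37 the C8 alcohol of step 22; 38 methacrylic anhydride
Product: 39 (4Z,6R,7R,8R,10S)-15-[(tert-butyldimethylsilyl)oxy]-3,10-epoxy-8-(methacryloyloxy)-1-oxogermacra-2,4,11(13)-trien-12,6-olide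
Conditions: 38, Et3N, DMAP (cat.), CH2Cl2, 0 °C to rt
Reagents that add atoms: none
Why: DMAP-catalysed acyl transfer (Steglich-type) to the secondary alcohol; the amine base is too weak to move the lactone, and the 5-endo oxa-Michael closure of O8 onto C13 is disfavoured.

Step 24
Reactants: 39 the silyl ether of step 23
Product: 40 (4Z,6R,7R,8R,10S)-3,10-epoxy-15-hydroxy-8-(methacryloyloxy)-1-oxogermacra-2,4,11(13)-trien-12,6-olide (CNP0180483.4)
Conditions: HF·pyridine, pyridine, THF, 0 °C to rt
Reagents that add atoms: none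
Why: Fluoride cleavage of the primary allylic silyl ether with buffered HF·pyridine, which spares both acrylate units, the esters and the vinylogous ester.

## Compound list

1 | (R)-(2-methyloxiran-2-yl)methanol | C[C@@]1(CO)CO1 | starting material
2 | (S)-2-{[(3,4-dimethoxybenzyl)oxy]methyl}-2-methyloxirane | COc1ccc(COC[C@]2(C)CO2)cc1OC | intermediate
3 | 1,3-dithiane | C1CSCSC1 | starting material
4 | 2-lithio-1,3-dithiane | [Li]C1SCCCS1 | intermediate
5 | (S)-1-[(3,4-dimethoxybenzyl)oxy]-3-(1,3-dithian-2-yl)-2-methylpropan-2-ol | COc1ccc(COC[C@@](C)(O)CC2SCCCS2)cc1OC | intermediate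
6 | (S)-5-(hydroxymethyl)furan-2(5H)-one | OC[C@H]1OC(=O)C=C1 | starting material
7 | (S)-5-{[(tert-butyldimethylsilyl)oxy]methyl}furan-2(5H)-one | CC(C)(C)[Si](C)(C)OC[C@H]1OC(=O)C=C1 | intermediate
8 | O,C-dilithio derivative of 5 (lithium alkoxide; lithium at C2 of the dithiane) | COc1ccc(COC[C@@](C)(O[Li])CC2([Li])SCCCS2)cc1OC | intermediate
9 | (4S,5S)-5-{[(tert-butyldimethylsilyl)oxy]methyl}-4-{2-[(S)-3-[(3,4-dimethoxybenzyl)oxy]-2-hydroxy-2-methylpropyl]-1,3-dithian-2-yl}dihydrofuran-2(3H)-one | CC(C)(C)[Si](C)(C)OC[C@H]1OC(=O)C[C@@H]1C2(C[C@](C)(O)COCc3ccc(OC)c(OC)c3)SCCCS2 | intermediate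
10 | lactol of 9 (carbonyl C12 reduced to CH–OH, both epimers) | CC(C)(C)[Si](C)(C)OC[C@H]1OC(O)C[C@@H]1C2(C[C@](C)(O)COCc3ccc(OC)c(OC)c3)SCCCS2 | intermediate
11 | [(2S,3S)-3-{2-[(S)-3-[(3,4-dimethoxybenzyl)oxy]-2-hydroxy-2-methylpropyl]-1,3-dithian-2-yl}-5-methoxytetrahydrofuran-2-yl]methanol (both C12 epimers) | OC[C@H]1OC(OC)C[C@@H]1C2(C[C@](C)(O)COCc3ccc(OC)c(OC)c3)SCCCS2 | intermediate
12 | (2S,3S)-3-{2-[(S)-3-[(3,4-dimethoxybenzyl)oxy]-2-hydroxy-2-methylpropyl]-1,3-dithian-2-yl}-5-methoxytetrahydrofuran-2-carbaldehyde | O=C[C@H]1OC(OC)C[C@@H]1C2(C[C@](C)(O)COCc3ccc(OC)c(OC)c3)SCCCS2 | intermediate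
13 | (S)-1-[(3,4-dimethoxybenzyl)oxy]-3-{2-[(2R,3S)-5-methoxy-2-vinyltetrahydrofuran-3-yl]-1,3-dithian-2-yl}-2-methylpropan-2-ol | C=C[C@H]1OC(OC)C[C@@H]1C2(C[C@](C)(O)COCc3ccc(OC)c(OC)c3)SCCCS2 | intermediate
14 | (S)-4-[(3,4-dimethoxybenzyl)oxy]-3-hydroxy-1-[(2R,3S)-5-methoxy-2-vinyltetrahydrofuran-3-yl]-3-methylbutan-1-one | C=C[C@H]1OC(OC)C[C@@H]1C(=O)C[C@](C)(O)COCc2ccc(OC)c(OC)c2 | intermediate
15 | (2S,4R)-1-[(3,4-dimethoxybenzyl)oxy]-4-[(2R,3R)-5-methoxy-2-vinyltetrahydrofuran-3-yl]-2-methylbutane-2,4-diol | C=C[C@H]1OC(OC)C[C@@H]1[C@H](O)C[C@](C)(O)COCc2ccc(OC)c(OC)c2 | intermediate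
16 | (2S,4R)-1-[(3,4-dimethoxybenzyl)oxy]-4-[(4-methoxybenzyl)oxy]-4-[(2R,3R)-5-methoxy-2-vinyltetrahydrofuran-3-yl]-2-methylbutan-2-ol | C=C[C@H]1OC(OC)C[C@@H]1[C@H](OCc2ccc(OC)cc2)C[C@](C)(O)COCc2ccc(OC)c(OC)c2 | intermediate
17 | trichloroethylene | ClC=C(Cl)Cl | starting material
18 | dichloroacetylene | ClC#CCl | intermediate
19 | 4-{[(2S,4R)-2-{[(E)-1,2-dichlorovinyl]oxy}-4-[(4-methoxybenzyl)oxy]-4-[(2R,3R)-5-methoxy-2-vinyltetrahydrofuran-3-yl]-2-methylbutoxy]methyl}-1,2-dimethoxybenzene | C=C[C@H]1OC(OC)C[C@@H]1[C@H](OCc2ccc(OC)cc2)C[C@](C)(O/C(Cl)=C\Cl)COCc2ccc(OC)c(OC)c2 | intermediate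
20 | (2S,4R)-2-{[(E)-1,2-dichlorovinyl]oxy}-4-[(4-methoxybenzyl)oxy]-4-[(2R,3R)-5-methoxy-2-vinyltetrahydrofuran-3-yl]-2-methylbutan-1-ol | C=C[C@H]1OC(OC)C[C@@H]1[C@H](OCc2ccc(OC)cc2)C[C@](C)(O/C(Cl)=C\Cl)CO | intermediate
21 | (2S,4R)-2-{[(E)-1,2-dichlorovinyl]oxy}-4-[(4-methoxybenzyl)oxy]-4-[(2R,3R)-5-methoxy-2-vinyltetrahydrofuran-3-yl]-2-methylbutanal | C=C[C@H]1OC(OC)C[C@@H]1[C@H](OCc2ccc(OC)cc2)C[C@](C)(O/C(Cl)=C\Cl)C=O | intermediate
22 | (4S,6R)-4-{[(E)-1,2-dichlorovinyl]oxy}-6-[(4-methoxybenzyl)oxy]-6-[(2R,3R)-5-methoxy-2-vinyltetrahydrofuran-3-yl]-4-methylhex-1-en-3-ol (both C3 epimers) | C=C[C@H]1OC(OC)C[C@@H]1[C@H](OCc2ccc(OC)cc2)C[C@](C)(O/C(Cl)=C\Cl)C(O)C=C | intermediate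
23 | (3aR,4R,6S,9aR,Z)-6-{[(E)-1,2-dichlorovinyl]oxy}-2-methoxy-4-[(4-methoxybenzyl)oxy]-6-methyl-2,3,3a,4,5,6,7,9a-octahydrocycloocta[b]furan-7-ol (epimers at C2 and C7 of this name) | COc1ccc(cc1)CO[C@@H]1C[C@](C)(O/C(Cl)=C\Cl)C(O)/C=C\[C@H]2OC(OC)C[C@@H]21 | intermediate
24 | formaldehyde | C=O | starting material
25 | lithium alkoxide of the 6-(chloroethynyloxy) analogue of 23 | COc1ccc(cc1)CO[C@@H]1C[C@](C)(OC#CCl)C(O[Li])/C=C\[C@H]2OC(OC)C[C@@H]21 | intermediate
26 | dilithio species: C1 alkoxide and lithium on the alkyne terminus C4 | COc1ccc(cc1)CO[C@@H]1C[C@](C)(OC#C[Li])C(O[Li])/C=C\[C@H]2OC(OC)C[C@@H]21 | intermediate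
27 | (3aR,4R,6S,9aR,Z)-6-[(3-hydroxyprop-1-yn-1-yl)oxy]-2-methoxy-4-[(4-methoxybenzyl)oxy]-6-methyl-2,3,3a,4,5,6,7,9a-octahydrocycloocta[b]furan-7-ol | COc1ccc(cc1)CO[C@@H]1C[C@](C)(OC#CCO)C(O)/C=C\[C@H]2OC(OC)C[C@@H]21 | intermediate
28 | (3aR,4R,6S,9aR,Z)-6-({3-[(tert-butyldimethylsilyl)oxy]prop-1-yn-1-yl}oxy)-2-methoxy-4-[(4-methoxybenzyl)oxy]-6-methyl-2,3,3a,4,5,6,7,9a-octahydrocycloocta[b]furan-7-ol | COc1ccc(cc1)CO[C@@H]1C[C@](C)(OC#CCO[Si](C)(C)C(C)(C)C)C(O)/C=C\[C@H]2OC(OC)C[C@@H]21 | intermediate
29 | (3aR,4R,6S,9aR,Z)-6-({3-[(tert-butyldimethylsilyl)oxy]prop-1-yn-1-yl}oxy)-2-methoxy-4-[(4-methoxybenzyl)oxy]-6-methyl-3,3a,4,5,6,9a-hexahydrocycloocta[b]furan-7(2H)-one | COc1ccc(cc1)CO[C@@H]1C[C@](C)(OC#CCO[Si](C)(C)C(C)(C)C)C(=O)/C=C\[C@H]2OC(OC)C[C@@H]21 | intermediate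
30 | cyclobutene photoadduct of 29: C2–C3 and C4–C5 bonded, C3=C4 double bond, four-membered ring cis-fused to the eight-membered ring with H2 and H5 on the face opposite to O10 | O=C1[C@@H]2C3=C(CO[Si](C)(C)C(C)(C)C)[C@@H]2[C@H]2OC(OC)C[C@@H]2[C@H](OCc2ccc(OC)cc2)C[C@]1(C)O3 | intermediate
31 | (4Z,6R,7R,8R,10S)-15-[(tert-butyldimethylsilyl)oxy]-3,10:6,12-diepoxy-12-methoxy-8-[(4-methoxybenzyl)oxy]-13-norgermacra-2,4-dien-1-one (both C12 epimers) | COc1ccc(cc1)CO[C@@H]1C[C@]2(C)OC(=CC2=O)/C(CO[Si](C)(C)C(C)(C)C)=C\[C@H]2OC(OC)C[C@@H]21 | intermediate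
32 | lactol of 31 (12-hydroxy in place of 12-methoxy) | COc1ccc(cc1)CO[C@@H]1C[C@]2(C)OC(=CC2=O)/C(CO[Si](C)(C)C(C)(C)C)=C\[C@H]2OC(O)C[C@@H]21 | intermediate
33 | (4Z,6R,7R,8R,10S)-15-[(tert-butyldimethylsilyl)oxy]-3,10-epoxy-8-[(4-methoxybenzyl)oxy]-1-oxo-13-norgermacra-2,4-dien-12,6-olide | COc1ccc(cc1)CO[C@@H]1C[C@]2(C)OC(=CC2=O)/C(CO[Si](C)(C)C(C)(C)C)=C\[C@H]2OC(=O)C[C@@H]21 | intermediate
34 | 11-(dimethylaminomethyl) derivative of 33 (C11 epimers) | COc1ccc(cc1)CO[C@@H]1C[C@]2(C)OC(=CC2=O)/C(CO[Si](C)(C)C(C)(C)C)=C\[C@H]2OC(=O)C(CN(C)C)[C@@H]21 | intermediate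
35 | 11-(trimethylammoniomethyl) iodide derived from 34 | COc1ccc(cc1)CO[C@@H]1C[C@]2(C)OC(=CC2=O)/C(CO[Si](C)(C)C(C)(C)C)=C\[C@H]2OC(=O)C(C[N+](C)(C)C)[C@@H]21.[I-] | intermediate
36 | (4Z,6R,7R,8R,10S)-15-[(tert-butyldimethylsilyl)oxy]-3,10-epoxy-8-[(4-methoxybenzyl)oxy]-1-oxogermacra-2,4,11(13)-trien-12,6-olide | COc1ccc(cc1)CO[C@@H]1C[C@]2(C)OC(=CC2=O)/C(CO[Si](C)(C)C(C)(C)C)=C\[C@H]2OC(=O)C(=C)[C@@H]21 | intermediate
37 | (4Z,6R,7R,8R,10S)-15-[(tert-butyldimethylsilyl)oxy]-3,10-epoxy-8-hydroxy-1-oxogermacra-2,4,11(13)-trien-12,6-olide | O[C@@H]1C[C@]2(C)OC(=CC2=O)/C(CO[Si](C)(C)C(C)(C)C)=C\[C@H]2OC(=O)C(=C)[C@@H]21 | intermediate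
38 | methacrylic anhydride | CC(=C)C(=O)OC(=O)C(C)=C | starting material
39 | (4Z,6R,7R,8R,10S)-15-[(tert-butyldimethylsilyl)oxy]-3,10-epoxy-8-(methacryloyloxy)-1-oxogermacra-2,4,11(13)-trien-12,6-olide | C=C(C)C(=O)O[C@@H]1C[C@]2(C)OC(=CC2=O)/C(CO[Si](C)(C)C(C)(C)C)=C\[C@H]2OC(=O)C(=C)[C@@H]21 | intermediate
40 | (4Z,6R,7R,8R,10S)-3,10-epoxy-15-hydroxy-8-(methacryloyloxy)-1-oxogermacra-2,4,11(13)-trien-12,6-olide (CNP0180483.4) | C=C(C)C(=O)O[C@@H]1C[C@]2(C)OC(=CC2=O)/C(CO)=C\[C@H]2OC(=O)C(=C)[C@@H]21 | target

## Step count and least certain steps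

Total step count: 24. Longest linear sequence: 23 steps (1 to 40 through steps 1, 2 and 4–24; step 3 is a one-step side branch).

**Step 19 (key step, proposed new method).**
- What may go wrong: closure of the diradical with a trans ring fusion, or Z-to-E isomerisation of the excited cyclooctenone followed by thermal stepwise addition; either would lead to the 4E diene.
- Also possible: hydrogen abstraction by the vinyl radical instead of ring closure; retro-ene loss of the tertiary alkynyl ether as a ketene, or its hydration by traces of acid; and light-induced isomerisation at C4=C5 of the product.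
- Fallback (known chemistry), from 16 back to 31:
  - DDQ removes the 3,4-dimethoxybenzyl ether to give the 1,2-diol F1.
  - Parikh–Doering oxidation of its primary hydroxyl gives the α-hydroxy aldehyde F2.
  - The lithium acetylide of the enyne F3 adds to give the propargylic diol F4. F3 is prepared separately from 2-bromoprop-2-en-1-ol by silylation, Sonogashira coupling with ethynyltrimethylsilane and C-desilylation.
  - MnO2 oxidises F4 to the ynone F5.
  - Ph3PAuCl/AgOTf closes the furan-3(2H)-one by the known 5-endo-dig cyclisation of α′-hydroxy ynones to give F6.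
  - Ring-closing metathesis between the 1,1-disubstituted alkene at C4 and the vinyl group on C6, with the second-generation Hoveyda–Grubbs catalyst (H2IMes)Cl2Ru=CH(2-iPrOC6H4) in toluene at high dilution and 80 °C, closes the ten-membered ring at C4=C5 and returns to 31. The Z alkene is expected as the less strained one but is not secured by this closure.

**Step 16 (ynol ether formation).**
- What may go wrong: intramolecular attack of the neighbouring C1 alkoxide on C3 of the dichlorovinyl or chloroalkynyl ether (five-membered ketene acetal), incomplete chlorine–lithium exchange, or decomposition of the tertiary alkynyl ether on work-up.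
- Fallback, from 23 back to 28: the C1 hydroxyl is first silylated (Me3SiCl, Et3N) to the trimethylsilyl ether F7. n-BuLi and 24 then give the propargylic alcohol F8 without a free alkoxide next to the reacting centre. Silylation with t-BuMe2SiCl gives the bis-silyl ether F9, and K2CO3 in MeOH removes only the trimethylsilyl group to return 28.

**Step 15 (eight-membered ring-closing metathesis).**
- What may go wrong: slow initiation at the hindered allylic carbinol next to the quaternary carbon, so that oligomerisation through the C6 vinyl group outruns closure of the medium ring.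
- Fallback, from 21 back to 23: Nozaki–Hiyama–Kishi coupling (CrCl2, NiCl2 cat., DMF) of 21 with (E)-1-iodohepta-1,6-diene F10 gives the relay substrate F11. The catalyst loads at the unhindered terminal alkene, expels cyclopentene and is delivered to C2, from where it closes onto the C6 vinyl group (relay ring-closing metathesis) to give 23.

**Step 9 (directed reduction).**
- What may go wrong: poor facial selectivity, because the directing carbinol is quaternary and the chelate must place the methyl group axial; 1,2-induction from C7 may also oppose it.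
- Fallback, from 14 back to 15: 14 is reduced without chelation control (NaBH4, MeOH) and the C8 epimer F12 is separated. Mitsunobu inversion with 4-nitrobenzoic acid (PPh3, diisopropyl azodicarboxylate) gives the ester F13 with the required C8 configuration, and methanolysis (K2CO3, MeOH) returns 15.

**Step 4 (conjugate addition of the dianion).**
- What may go wrong: the alkoxide-bearing dianion may aggregate and react slowly, add to the lactone carbonyl (1,2), or be formed in competition with deprotonation at the benzylic ether.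
- Fallback, from 5 back to 11: the tertiary hydroxyl is silylated (Et3SiOTf, 2,6-lutidine) to F14. Its mono-anion (t-BuLi, THF/HMPA, −78 °C) is added to 7 to give F15. The conditions of step 5 then remove both silyl groups while forming the acetal, returning 11.

## Further compounds

F1 | step 19 | (2S,4R)-4-[(4-methoxybenzyl)oxy]-4-[(2R,3R)-5-methoxy-2-vinyltetrahydrofuran-3-yl]-2-methylbutane-1,2-diol | C=C[C@H]1OC(OC)C[C@@H]1[C@H](OCc2ccc(OC)cc2)C[C@](C)(O)CO
F2 | step 19 | (2S,4R)-2-hydroxy-4-[(4-methoxybenzyl)oxy]-4-[(2R,3R)-5-methoxy-2-vinyltetrahydrofuran-3-yl]-2-methylbutanal | C=C[C@H]1OC(OC)C[C@@H]1[C@H](OCc2ccc(OC)cc2)C[C@](C)(O)C=O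
F3 | step 19 | tert-butyldimethyl[(2-methylenebut-3-yn-1-yl)oxy]silane | C#CC(=C)CO[Si](C)(C)C(C)(C)C
F4 | step 19 | (6S,8R)-1-[(tert-butyldimethylsilyl)oxy]-8-[(4-methoxybenzyl)oxy]-8-[(2R,3R)-5-methoxy-2-vinyltetrahydrofuran-3-yl]-6-methyl-2-methyleneoct-3-yne-5,6-diol (both C5 epimers) | C=C[C@H]1OC(OC)C[C@@H]1[C@H](OCc2ccc(OC)cc2)C[C@](C)(O)C(O)C#CC(=C)CO[Si](C)(C)C(C)(C)C
F5 | step 19 | (6S,8R)-1-[(tert-butyldimethylsilyl)oxy]-6-hydroxy-8-[(4-methoxybenzyl)oxy]-8-[(2R,3R)-5-methoxy-2-vinyltetrahydrofuran-3-yl]-6-methyl-2-methyleneoct-3-yn-5-one | C=C[C@H]1OC(OC)C[C@@H]1[C@H](OCc2ccc(OC)cc2)C[C@](C)(O)C(=O)C#CC(=C)CO[Si](C)(C)C(C)(C)C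
F6 | step 19 | (S)-5-{3-[(tert-butyldimethylsilyl)oxy]prop-1-en-2-yl}-2-{(R)-2-[(4-methoxybenzyl)oxy]-2-[(2R,3R)-5-methoxy-2-vinyltetrahydrofuran-3-yl]ethyl}-2-methylfuran-3(2H)-one | C=C[C@H]1OC(OC)C[C@@H]1[C@H](OCc2ccc(OC)cc2)C[C@]2(C)OC(=CC2=O)C(=C)CO[Si](C)(C)C(C)(C)C
F7 | step 16 | trimethylsilyl ether of 23 at the C1 hydroxyl | COc1ccc(cc1)CO[C@@H]1C[C@](C)(O/C(Cl)=C\Cl)C(O[Si](C)(C)C)/C=C\[C@H]2OC(OC)C[C@@H]21
F8 | step 16 | C1 trimethylsilyl ether of 27 | COc1ccc(cc1)CO[C@@H]1C[C@](C)(OC#CCO)C(O[Si](C)(C)C)/C=C\[C@H]2OC(OC)C[C@@H]21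
F9 | step 16 | C1 trimethylsilyl ether of 28 | COc1ccc(cc1)CO[C@@H]1C[C@](C)(OC#CCO[Si](C)(C)C(C)(C)C)C(O[Si](C)(C)C)/C=C\[C@H]2OC(OC)C[C@@H]21
F10 | step 15 | (E)-1-iodohepta-1,6-diene | I/C=C/CCCC=C
F11 | step 15 | (6E,9S,11R)-9-{[(E)-1,2-dichlorovinyl]oxy}-11-[(4-methoxybenzyl)oxy]-11-[(2R,3R)-5-methoxy-2-vinyltetrahydrofuran-3-yl]-9-methylundeca-1,6-dien-8-ol (both C8 epimers) | C=C[C@H]1OC(OC)C[C@@H]1[C@H](OCc2ccc(OC)cc2)C[C@](C)(O/C(Cl)=C\Cl)C(O)/C=C/CCCC=C
F12 | step 9 | (2S,4S)-1-[(3,4-dimethoxybenzyl)oxy]-4-[(2R,3R)-5-methoxy-2-vinyltetrahydrofuran-3-yl]-2-methylbutane-2,4-diol | C=C[C@H]1OC(OC)C[C@@H]1[C@@H](O)C[C@](C)(O)COCc2ccc(OC)c(OC)c2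
F13 | step 9 | (1R,3S)-4-[(3,4-dimethoxybenzyl)oxy]-3-hydroxy-1-[(2R,3R)-5-methoxy-2-vinyltetrahydrofuran-3-yl]-3-methylbutyl 4-nitrobenzoate | C=C[C@H]1OC(OC)C[C@@H]1[C@H](OC(=O)c2ccc(cc2)[N+](=O)[O-])C[C@](C)(O)COCc2ccc(OC)c(OC)c2
F14 | step 4 | (S)-{[1-[(3,4-dimethoxybenzyl)oxy]-3-(1,3-dithian-2-yl)-2-methylpropan-2-yl]oxy}triethylsilane | COc1ccc(COC[C@@](C)(O[Si](CC)(CC)CC)CC2SCCCS2)cc1OC
F15 | step 4 | (4S,5S)-5-{[(tert-butyldimethylsilyl)oxy]methyl}-4-{2-[(S)-3-[(3,4-dimethoxybenzyl)oxy]-2-methyl-2-[(triethylsilyl)oxy]propyl]-1,3-dithian-2-yl}dihydrofuran-2(3H)-one | CC(C)(C)[Si](C)(C)OC[C@H]1OC(=O)C[C@@H]1C2(C[C@](C)(O[Si](CC)(CC)CC)COCc3ccc(OC)c(OC)c3)SCCCS2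
A1 | alternative 1 | ten-membered 3,8-dione with the 4Z alkene, methoxymethyl ethers at C1 and C10, silyl ethers at C6 and C15 and a 2-(4-methoxybenzyloxy)ethyl group at C7 | O=C1C[C@](C)(OCOC)[C@@H](OCOC)CC(=O)/C(CO[Si](C)(C)C(C)(C)C)=C\[C@@H](O[Si](C)(C)C(C)(C)C)[C@@H]1CCOCc2ccc(OC)cc2
A2 | alternative 2 | oxygen-bridged (C3–O–C10) cyclodecadienone with a C8 silyl enol ether, a C6 triethylsilyl ether, a C15 4-methoxybenzyl ether and a methyl acetate arm at C7 | CC(C)(C)[Si](C)(C)O/C1=C(CC(=O)OC)/[C@H](O[Si](CC)(CC)CC)/C=C(COCc3ccc(OC)cc3)\[C@@H]2CC(=O)[C@](C)(C1)O2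
A3 | alternative 3 | 13-nor lactone core with furanone, 4Z alkene, C8 tert-butyldimethylsilyl ether and free C15 hydroxyl | CC(C)(C)[Si](C)(C)O[C@@H]1C[C@]2(C)OC(=CC2=O)/C(CO)=C\[C@H]2OC(=O)C[C@@H]21
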